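Plan
1. Locants are daucane locants: C1 quaternary C–Me, C2/C3 CH2, C4 isopropyl carbinol, C5 ring-fusion CH, C6 anisoate carbon, C7 CH2, C8 C–Me, C9 CH, C10 acetate carbon. Retrosynthetically the two esters are removed, the C10–O/8,9-alkene unit is traced back to a 9,10-alkene, and the C6 carbinol to a ketone.
2. Enabling feature: in the seven-membered ring the C6 carbonyl lies between C5 and C7, and the tertiary carbinol C4 of the five-membered ring is bonded to C5. C4(O)–C5–C6(=O)–C7 is therefore an opened C4/C5-epoxy enol silane (a C5–C6–C7 silyloxyallyl cation), and C8–C9–C10–C1 is a 1,3-diene tied to C4 through C2–C3.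
3. The hydroazulenone is cut at C1–C5 and C7–C8 in one operation. The open chain is then cut at C6–C7 (MeMgBr), C4–isopropyl (carbocupration), C5–C6 (acetylide carboxylation), C4–C5 (alkyne homologation), C2–C3 (Johnson–Claisen) and C1–C10 (Grignard).
4. Forward: the chain is assembled linearly from crotonaldehyde (steps 1–11). In step 12 the five-membered ring (C1–C5) and the seven-membered ring (C7–C8) close together. Steps 13–19 adjust oxidation levels and esters.
5. Stereochemistry: C4 comes from Sharpless epoxidation (D-(−)-tartrate) of a geometrically defined allylic alcohol, C5 from inversion at the epoxide carbon in the cycloaddition, and C1 from the diene face that reacts. C6 is set by hydride delivery from the C4 hydroxyl, and C10 by epoxidation anti to the C1 methyl followed by opening at C9.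

Key step: step 12

Remark: systematic names use azulene numbering (C3 = C4, C3a = C5, C4 = C6, C6 = C8, C7 = C9, C8 = C10, C8a = C1 of the daucane locants). The C8 centre created in step 12 is not present in the target and is drawn as the outcome of suprafacial bonding to the (E,E)-diene.

Step 1
Reactants: 1 (2E)-but-2-enal (crotonaldehyde); 2 isopropenylmagnesium bromide
Product: 3 (4E)-2-methylhexa-1,4-dien-3-ol (racemic)
Conditions: THF, −78 → 0 °C; aq. NH4Cl
Reagents that add atoms: none
Why: Grignard 1,2-addition of the alkenylmagnesium reagent to the enal carbonyl is faster than conjugate addition in THF at low temperature; the carbinol centre formed is racemic and is consumed in step 2.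

Step 2
Reactants: 3 (4E)-2-methylhexa-1,4-dien-3-ol; 4 triethyl orthoacetate
Product: 6 ethyl (4E,6E)-4-methylocta-4,6-dienoate, via ketene acetal 5 (not isolated)
Conditions: MeC(OEt)3 (excess), EtCO2H (cat.), 135 °C, EtOH distilled off
Reagents that add atoms: none
Why: Johnson–Claisen rearrangement: the mixed ketene acetal rearranges through a chair transition state with the propenyl group equatorial and bonds at the unsubstituted CH2 terminus of the isopropenyl group in preference to the methyl-bearing propenyl terminus, which should give the 4E trisubstituted alkene conjugated to the retained E-propenyl unit.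

Step 3
Reactants: 6 ethyl (4E,6E)-4-methylocta-4,6-dienoate
Product: 8 (5E,7E)-5-methylnona-5,7-dien-1-yne, via dienal 7 (not isolated)
Conditions: DIBAL-H (1.1 equiv), CH2Cl2, −78 °C; then MeOH, K2CO3, dimethyl (1-diazo-2-oxopropyl)phosphonate, −78 °C → rt; Rochelle salt
Reagents that add atoms: dimethyl (1-diazo-2-oxopropyl)phosphonate (Bestmann–Ohira reagent), COP(=O)(OC)C(=[N+]=[N-])C(C)=O
Why: Partial DIBAL-H reduction stops at the aluminium hemiacetal at −78 °C, and the aldehyde set free by methanol undergoes Seyferth–Gilbert homologation with the Bestmann–Ohira reagent in the same flask (a known one-pot ester-to-alkyne conversion) without touching the unactivated diene.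

Step 4
Reactants: 8 (5E,7E)-5-methylnona-5,7-dien-1-yne
Product: 10 ethyl (6E,8E)-6-methyldeca-6,8-dien-2-ynoate, via lithium acetylide 9 (not isolated)
Conditions: n-BuLi, THF, −78 °C; ClCO2Et, −78 → 0 °C
Reagents that add atoms: ethyl chloroformate, CCOC(=O)Cl
Why: Deprotonation of the terminal alkyne and C-acylation of the lithium acetylide with a chloroformate is the standard route to 2-alkynoates.

Step 5
Reactants: 10 ethyl (6E,8E)-6-methyldeca-6,8-dien-2-ynoate; 11 isopropylmagnesium chloride
Product: 13 ethyl (2E,6E,8E)-6-methyl-3-(propan-2-yl)deca-2,6,8-trienoate, via alkenylcopper 12 (not isolated)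
Conditions: i-PrMgCl (11), CuBr·SMe2 (1 equiv each), THF, −78 °C; add 10, −78 °C; MeOH then aq. NH4Cl at −78 °C
Reagents that add atoms: none
Why: Syn-carbocupration (organocopper conjugate addition) of the alkynoate at −78 °C followed by protonation of the alkenylcopper in the cold puts hydrogen where copper was, so isopropyl ends trans to the ester and the C4=C5 geometry (2E, ester cis to the dienyl chain) is set stereospecifically.

Step 6
Reactants: 13 ethyl (2E,6E,8E)-6-methyl-3-(propan-2-yl)deca-2,6,8-trienoate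
Product: 14 (2E,6E,8E)-6-methyl-3-(propan-2-yl)deca-2,6,8-trien-1-ol
Conditions: DIBAL-H (2.5 equiv), CH2Cl2, −78 → −20 °C; Rochelle salt
Reagents that add atoms: none
Why: DIBAL-H reduces the conjugated ester by two 1,2-hydride additions to the allylic alcohol and leaves the three C=C bonds and their geometry untouched.

Step 7
Reactants: 14 (2E,6E,8E)-6-methyl-3-(propan-2-yl)deca-2,6,8-trien-1-ol
Product: 15 [(2R,3R)-3-[(3E,5E)-3-methylhepta-3,5-dien-1-yl]-3-(propan-2-yl)oxiran-2-yl]methanol
Conditions: Ti(OiPr)4 (10 mol %), D-(−)-diethyl tartrate (12 mol %), t-BuOOH (anhydrous), 4 Å MS, CH2Cl2, −20 °C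
Reagents that add atoms: tert-butyl hydroperoxide, CC(C)(C)OO
Why: Katsuki–Sharpless asymmetric epoxidation acts only on the allylic alcohol double bond, and with D-(−)-diethyl tartrate the titanium–tartrate complex should deliver oxygen to the face that gives the (2R,3R)-epoxy alcohol, which fixes C4 and C5 absolutely.

Step 8
Reactants: 15 [(2R,3R)-3-[(3E,5E)-3-methylhepta-3,5-dien-1-yl]-3-(propan-2-yl)oxiran-2-yl]methanol
Product: 16 (2S,3R)-3-[(3E,5E)-3-methylhepta-3,5-dien-1-yl]-3-(propan-2-yl)oxirane-2-carbaldehyde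
Conditions: Dess–Martin periodinane, NaHCO3, CH2Cl2, 0 °C → rt
Reagents that add atoms: none
Why: Dess–Martin oxidation, buffered with bicarbonate, converts the primary epoxy alcohol into the epoxy aldehyde without acid that could open the epoxide or isomerise the diene.

Step 9
Reactants: 16 (2S,3R)-3-[(3E,5E)-3-methylhepta-3,5-dien-1-yl]-3-(propan-2-yl)oxirane-2-carbaldehyde
Product: 17 1-[(2R,3R)-3-[(3E,5E)-3-methylhepta-3,5-dien-1-yl]-3-(propan-2-yl)oxiran-2-yl]ethan-1-ol (both carbinol epimers)
Conditions: MeMgBr, THF, −78 °C; aq. NH4Cl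
Reagents that add atoms: methylmagnesium bromide, C[Mg]Br
Why: Grignard addition to the aldehyde at −78 °C is far faster than opening of the trisubstituted epoxide; the new carbinol centre need not be controlled because it is oxidised in step 10.

Step 10
Reactants: 17 1-[(2R,3R)-3-[(3E,5E)-3-methylhepta-3,5-dien-1-yl]-3-(propan-2-yl)oxiran-2-yl]ethan-1-ol
Product: 18 1-[(2S,3R)-3-[(3E,5E)-3-methylhepta-3,5-dien-1-yl]-3-(propan-2-yl)oxiran-2-yl]ethan-1-one
Conditions: Dess–Martin periodinane, NaHCO3, CH2Cl2, 0 °C → rt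
Reagents that add atoms: none
Why: Dess–Martin oxidation converges both carbinol epimers on the α,β-epoxy methyl ketone, whose oxiranyl C–H does not enolise under these conditions.

Step 11
Reactants: 18 1-[(2S,3R)-3-[(3E,5E)-3-methylhepta-3,5-dien-1-yl]-3-(propan-2-yl)oxiran-2-yl]ethan-1-one
Product: 20 triethyl({1-[(2S,3R)-3-[(3E,5E)-3-methylhepta-3,5-dien-1-yl]-3-(propan-2-yl)oxiran-2-yl]ethenyl}oxy)silane, via lithium enolate 19 (not isolated)
Conditions: LiHMDS, THF, −78 °C; Et3SiCl; pentane/aq. NaHCO3, filtration through Et3N-deactivated silica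
Reagents that add atoms: chlorotriethylsilane, CC[Si](Cl)(CC)CC
Why: Kinetic enolisation with LiHMDS occurs only at the methyl group, since the oxiranyl C5–H is not removed, and O-silylation of the lithium enolate with Et3SiCl gives the 2-silyloxyalk-1-ene (silyl enol ether formation).

Step 12
Reactants: 20 triethyl({1-[(2S,3R)-3-[(3E,5E)-3-methylhepta-3,5-dien-1-yl]-3-(propan-2-yl)oxiran-2-yl]ethenyl}oxy)silane
Product: 21 (3R,3aR,6R,8aR)-6,8a-dimethyl-3-(propan-2-yl)-3-[(triethylsilyl)oxy]-2,3,3a,5,6,8a-hexahydroazulen-4(1H)-one (trans-fused; 8a-methyl syn to the 3-silyloxy group and anti to H3a)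
Conditions: Et3SiOTf (0.1–0.2 equiv), CH2Cl2 (0.01 M), −78 °C; Et3N, then aq. NaHCO3
Reagents that add atoms: none
Why: Et3SiOTf silylates the epoxide oxygen, the C5–O bond ionises with π-assistance from the enol silane while the diene terminus C1 bonds to C5 from the side opposite the leaving oxygen, the resulting C10–C9–C8 allyl cation is captured at C8 by the enol silane carbon C7, and the silyloxocarbenium ion hands Et3Si+ back to triflate, so the acid turns over and the silyl group that opened the epoxide stays on O4. The closest known reaction is the silyl triflate-catalysed intramolecular (4+3) cycloaddition of enantiopure 3,4-epoxy-2-silyloxyalk-1-enes with dienes or furans tethered through the distal epoxide carbon, which transfers the epoxide chirality to the cycloadduct. The five-membered ring closes by attack of the tethered alkene carbon C1 on the epoxide carbon C5 (exo with respect to the C1=C10 bond, endo with respect to the epoxide, possible because C5 is an incipient silyloxyallyl cation), and the seven-membered ring closes by union of C7 with C8, the second bond of the (4+3) array, which leaves C9=C10 inside the ring. C4 is carried over unchanged from the Sharpless epoxide, C5 is set by inversion at the epoxide carbon (H5 cis to isopropyl, C6 cis to O4), C1 is set by the diene face that reacts, and C8 follows from suprafacial bonding to the (E,E)-diene, which puts the C8 hydrogen cis to the C1 methyl. The step needs ionisation at C5 and not at the tertiary C4, which the allylic enol silane secures, and it needs the dienyl arm on C1 to lie anti to the silyloxyvinyl arm on C5 (trans ring fusion, C1 methyl syn to O4), which should follow because the silylated oxygen on C4 and the silyloxyvinyl group crowd one face of the forming cyclopentane and leave room there only for the methyl group, the isopropyl group pointing away from the ring. High dilution and low temperature keep the cation intramolecular and suppress proton loss.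

Step 13
Reactants: 21 (3R,3aR,6R,8aR)-6,8a-dimethyl-3-(propan-2-yl)-3-[(triethylsilyl)oxy]-2,3,3a,5,6,8a-hexahydroazulen-4(1H)-one
Product: 22 (3R,3aR,6R,8aR)-3-hydroxy-6,8a-dimethyl-3-(propan-2-yl)-2,3,3a,5,6,8a-hexahydroazulen-4(1H)-one
Conditions: HF·pyridine, pyridine, THF, 0 °C → rt
Reagents that add atoms: none
Why: Fluoride-induced desilylation with buffered HF·pyridine cleaves the tertiary triethylsilyl ether under mildly acidic conditions, which avoids retro-aldol cleavage and C5 epimerisation of the β-hydroxy ketone.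

Step 14
Reactants: 22 (3R,3aR,6R,8aR)-3-hydroxy-6,8a-dimethyl-3-(propan-2-yl)-2,3,3a,5,6,8a-hexahydroazulen-4(1H)-one
Product: 23 (3R,3aS,4S,6R,8aR)-6,8a-dimethyl-3-(propan-2-yl)-1,2,3,3a,4,5,6,8a-octahydroazulene-3,4-diol
Conditions: Me4NBH(OAc)3, MeCN/AcOH (1:1), −30 → −10 °C
Reagents that add atoms: none
Why: Evans–Saksena reduction: ligand exchange at boron with the C4 hydroxyl gives an alkoxydiacetoxyborohydride that delivers hydride to the C6 carbonyl intramolecularly from the face of O4, so H6 enters syn to O4 and the new hydroxyl stands anti to it (1,3-anti diol, 4S in azulene numbering).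

Step 15
Reactants: 23 (3R,3aS,4S,6R,8aR)-6,8a-dimethyl-3-(propan-2-yl)-1,2,3,3a,4,5,6,8a-octahydroazulene-3,4-diol; 24 4-methoxybenzoyl chloride
Product: 25 (3R,3aS,4S,6R,8aR)-3-hydroxy-6,8a-dimethyl-3-(propan-2-yl)-1,2,3,3a,4,5,6,8a-octahydroazulen-4-yl 4-methoxybenzoate
Conditions: pyridine, DMAP (cat.), CH2Cl2, 0 °C → rt
Reagents that add atoms: none
Why: DMAP-catalysed acylation (nucleophilic catalysis) esterifies the secondary C6 hydroxyl, while the tertiary C4 hydroxyl is too hindered to react under these conditions.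

Step 16
Reactants: 25 (3R,3aS,4S,6R,8aR)-3-hydroxy-6,8a-dimethyl-3-(propan-2-yl)-1,2,3,3a,4,5,6,8a-octahydroazulen-4-yl 4-methoxybenzoate
Product: 26 (3R,3aS,4S,6R,7R,8S,8aS)-7,8-epoxy-3-hydroxy-6,8a-dimethyl-3-(propan-2-yl)decahydroazulen-4-yl 4-methoxybenzoate (epoxide oxygen anti to the 8a-methyl group)
Conditions: m-CPBA, NaHCO3, CH2Cl2, 0 °C
Reagents that add atoms: 3-chloroperoxybenzoic acid, OOC(=O)c1cccc(Cl)c1
Why: Prilezhaev epoxidation of the only C=C bond should occur on the face opposite the angular C1 methyl group, which is fixed over the lower face of C10, so the epoxide oxygen ends syn to H5.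

Step 17
Reactants: 26 (3R,3aS,4S,6R,7R,8S,8aS)-7,8-epoxy-3-hydroxy-6,8a-dimethyl-3-(propan-2-yl)decahydroazulen-4-yl 4-methoxybenzoate
Product: 27 (3R,3aS,4S,6R,7S,8S,8aS)-3,8-dihydroxy-6,8a-dimethyl-7-(phenylselanyl)-3-(propan-2-yl)decahydroazulen-4-yl 4-methoxybenzoate
Conditions: (PhSe)2, NaBH4, EtOH, rt; then 26, 50 °C
Reagents that add atoms: diphenyl diselenide, c1ccc(cc1)[Se][Se]c1ccccc1
Why: SN2 opening of the epoxide by the soft phenylselenolate takes place at C9, the carbon not flanked by the quaternary C1, with inversion, which leaves the C10 hydroxyl anti to the C1 methyl and places selenium on the same face as H8.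

Step 18
Reactants: 27 (3R,3aS,4S,6R,7S,8S,8aS)-3,8-dihydroxy-6,8a-dimethyl-7-(phenylselanyl)-3-(propan-2-yl)decahydroazulen-4-yl 4-methoxybenzoate
Product: 29 (3R,3aS,4S,8R,8aS)-3,8-dihydroxy-6,8a-dimethyl-3-(propan-2-yl)-1,2,3,3a,4,5,8,8a-octahydroazulen-4-yl 4-methoxybenzoate, via selenoxide 28 (not isolated)
Conditions: 30% H2O2, pyridine, THF, 0 °C → rt
Reagents that add atoms: none
Why: Oxidation to the selenoxide is followed by selenoxide syn-elimination, which takes the syn hydrogen on C8 and, as is general for β-hydroxy selenoxides, avoids the carbinol carbon, giving the 8,9-alkene and leaving the C10 configuration untouched.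

Step 19
Reactants: 29 (3R,3aS,4S,8R,8aS)-3,8-dihydroxy-6,8a-dimethyl-3-(propan-2-yl)-1,2,3,3a,4,5,8,8a-octahydroazulen-4-yl 4-methoxybenzoate
Product: 30 (3R,3aS,4S,8R,8aS)-8-(acetyloxy)-3-hydroxy-6,8a-dimethyl-3-(propan-2-yl)-1,2,3,3a,4,5,8,8a-octahydroazulen-4-yl 4-methoxybenzoate (CNP0256979.2)
Conditions: Ac2O, pyridine, DMAP (cat.), CH2Cl2, 0 °C → rt
Reagents that add atoms: acetic anhydride, CC(=O)OC(C)=O
Why: DMAP-catalysed acetylation with acetic anhydride esterifies the secondary allylic C10 hydroxyl, and the tertiary C4 hydroxyl stays free under these mild conditions.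

Compound list
1 | (2E)-but-2-enal (crotonaldehyde) | C/C=C/C=O | starting material
2 | isopropenylmagnesium bromide | CC(=C)[Mg]Br | starting material
3 | (4E)-2-methylhexa-1,4-dien-3-ol (racemic) | C/C=C/C(O)C(C)=C | intermediate
4 | triethyl orthoacetate | CCOC(C)(OCC)OCC | starting material
5 | 1-ethoxy-1-{[(4E)-2-methylhexa-1,4-dien-3-yl]oxy}ethene (ketene acetal) | C/C=C/C(OC(=C)OCC)C(C)=C | intermediate
6 | ethyl (4E,6E)-4-methylocta-4,6-dienoate | CCOC(=O)CC/C(C)=C/C=C/C | intermediate
7 | (4E,6E)-4-methylocta-4,6-dienal | O=CCC/C(C)=C/C=C/C | intermediate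
8 | (5E,7E)-5-methylnona-5,7-dien-1-yne | C#CCC/C(C)=C/C=C/C | intermediate
9 | [(5E,7E)-5-methylnona-5,7-dien-1-yn-1-yl]lithium | [Li]C#CCC/C(C)=C/C=C/C | intermediate
10 | ethyl (6E,8E)-6-methyldeca-6,8-dien-2-ynoate | CCOC(=O)C#CCC/C(C)=C/C=C/C | intermediate
11 | isopropylmagnesium chloride | CC(C)[Mg]Cl | starting material
12 | ethyl (2Z,6E,8E)-2-cuprio-6-methyl-3-(propan-2-yl)deca-2,6,8-trienoate (alkenylcopper, Cu cis to isopropyl) | CCOC(=O)/C([Cu])=C(/C(C)C)CC/C(C)=C/C=C/C | intermediate
13 | ethyl (2E,6E,8E)-6-methyl-3-(propan-2-yl)deca-2,6,8-trienoate | CCOC(=O)/C=C(/C(C)C)CC/C(C)=C/C=C/C | intermediate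
14 | (2E,6E,8E)-6-methyl-3-(propan-2-yl)deca-2,6,8-trien-1-ol | OC/C=C(/C(C)C)CC/C(C)=C/C=C/C | intermediate
15 | [(2R,3R)-3-[(3E,5E)-3-methylhepta-3,5-dien-1-yl]-3-(propan-2-yl)oxiran-2-yl]methanol | OC[C@H]1O[C@@]1(C(C)C)CC/C(C)=C/C=C/C | intermediate
16 | (2S,3R)-3-[(3E,5E)-3-methylhepta-3,5-dien-1-yl]-3-(propan-2-yl)oxirane-2-carbaldehyde | O=C[C@H]1O[C@@]1(C(C)C)CC/C(C)=C/C=C/C | intermediate
17 | 1-[(2R,3R)-3-[(3E,5E)-3-methylhepta-3,5-dien-1-yl]-3-(propan-2-yl)oxiran-2-yl]ethan-1-ol (both carbinol epimers) | CC(O)[C@H]1O[C@@]1(C(C)C)CC/C(C)=C/C=C/C | intermediate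
18 | 1-[(2S,3R)-3-[(3E,5E)-3-methylhepta-3,5-dien-1-yl]-3-(propan-2-yl)oxiran-2-yl]ethan-1-one | CC(=O)[C@H]1O[C@@]1(C(C)C)CC/C(C)=C/C=C/C | intermediate
19 | lithium enolate of 18 (methyl side, epoxide unchanged) | [Li]OC(=C)[C@H]1O[C@@]1(C(C)C)CC/C(C)=C/C=C/C | intermediate
20 | triethyl({1-[(2S,3R)-3-[(3E,5E)-3-methylhepta-3,5-dien-1-yl]-3-(propan-2-yl)oxiran-2-yl]ethenyl}oxy)silane | C=C(O[Si](CC)(CC)CC)[C@H]1O[C@@]1(C(C)C)CC/C(C)=C/C=C/C | intermediate
21 | (3R,3aR,6R,8aR)-6,8a-dimethyl-3-(propan-2-yl)-3-[(triethylsilyl)oxy]-2,3,3a,5,6,8a-hexahydroazulen-4(1H)-one | C[C@H]1C=C[C@@]2(C)CC[C@@](O[Si](CC)(CC)CC)(C(C)C)[C@@H]2C(=O)C1 | intermediate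
22 | (3R,3aR,6R,8aR)-3-hydroxy-6,8a-dimethyl-3-(propan-2-yl)-2,3,3a,5,6,8a-hexahydroazulen-4(1H)-one | C[C@H]1C=C[C@@]2(C)CC[C@@](O)(C(C)C)[C@@H]2C(=O)C1 | intermediate
23 | (3R,3aS,4S,6R,8aR)-6,8a-dimethyl-3-(propan-2-yl)-1,2,3,3a,4,5,6,8a-octahydroazulene-3,4-diol | C[C@H]1C=C[C@@]2(C)CC[C@@](O)(C(C)C)[C@@H]2[C@@H](O)C1 | intermediate
24 | 4-methoxybenzoyl chloride | COc1ccc(C(Cl)=O)cc1 | starting material
25 | (3R,3aS,4S,6R,8aR)-3-hydroxy-6,8a-dimethyl-3-(propan-2-yl)-1,2,3,3a,4,5,6,8a-octahydroazulen-4-yl 4-methoxybenzoate | COc1ccc(C(=O)O[C@H]2C[C@@H](C)C=C[C@@]3(C)CC[C@@](O)(C(C)C)[C@H]23)cc1 | intermediate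
26 | (3R,3aS,4S,6R,7R,8S,8aS)-7,8-epoxy-3-hydroxy-6,8a-dimethyl-3-(propan-2-yl)decahydroazulen-4-yl 4-methoxybenzoate | COc1ccc(C(=O)O[C@H]2C[C@@H](C)[C@H]4O[C@H]4[C@@]3(C)CC[C@@](O)(C(C)C)[C@H]23)cc1 | intermediate
27 | (3R,3aS,4S,6R,7S,8S,8aS)-3,8-dihydroxy-6,8a-dimethyl-7-(phenylselanyl)-3-(propan-2-yl)decahydroazulen-4-yl 4-methoxybenzoate | COc1ccc(C(=O)O[C@H]2C[C@@H](C)[C@H]([Se]c4ccccc4)[C@@H](O)[C@@]3(C)CC[C@@](O)(C(C)C)[C@H]23)cc1 | intermediate
28 | Se-oxide of 27 (7-benzeneseleninyl compound) | COc1ccc(C(=O)O[C@H]2C[C@@H](C)[C@H]([Se](=O)c4ccccc4)[C@@H](O)[C@@]3(C)CC[C@@](O)(C(C)C)[C@H]23)cc1 | intermediate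
29 | (3R,3aS,4S,8R,8aS)-3,8-dihydroxy-6,8a-dimethyl-3-(propan-2-yl)-1,2,3,3a,4,5,8,8a-octahydroazulen-4-yl 4-methoxybenzoate | COc1ccc(C(=O)O[C@H]2CC(C)=C[C@@H](O)[C@@]3(C)CC[C@@](O)(C(C)C)[C@H]23)cc1 | intermediate
30 | (3R,3aS,4S,8R,8aS)-8-(acetyloxy)-3-hydroxy-6,8a-dimethyl-3-(propan-2-yl)-1,2,3,3a,4,5,8,8a-octahydroazulen-4-yl 4-methoxybenzoate (CNP0256979.2) | COc1ccc(C(=O)O[C@H]2CC(C)=C[C@@H](OC(C)=O)[C@@]3(C)CC[C@@](O)(C(C)C)[C@H]23)cc1 | target

Total step count: 19. Longest linear sequence: 19 steps (1 → 30; compounds 2, 4, 11 and 24 enter as purchased reagents).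

Steps most likely to fail

Step 12. What may go wrong: the tether stands cis to the enol silane on the epoxide, so both new bonds cannot form from one stacked arrangement. Ring closure with the dienyl arm syn to the silyloxyvinyl arm (cis fusion, C1 epimeric with respect to C4), capture of the allyl cation at C10, or proton loss may then compete, and ionisation may spill over to the tertiary C4–O bond. Fallback: set out from ynoate 10 and build the C5-epimeric epoxide, in which the tether is trans to the enol silane (the best documented arrangement), then correct C5 by equilibration. Anti-hydroiodination (NaI, AcOH, 70 °C) should give ethyl (2Z,6E,8E)-3-iodo-6-methyldeca-2,6,8-trienoate F1. Substitution of iodide with retention by the isopropylcopper reagent from 11 (CuBr·SMe2, THF, −78 °C) should give ethyl (2Z,6E,8E)-6-methyl-3-(propan-2-yl)deca-2,6,8-trienoate F2, with isopropyl cis to the ester. DIBAL-H gives (2Z,6E,8E)-6-methyl-3-(propan-2-yl)deca-2,6,8-trien-1-ol F3. Sharpless epoxidation with L-(+)-diethyl tartrate should give [(2S,3R)-3-[(3E,5E)-3-methylhepta-3,5-dien-1-yl]-3-(propan-2-yl)oxiran-2-yl]methanol F4, which has the C4 configuration of 15 and the opposite C5. Dess–Martin oxidation gives the (2R,3R)-oxirane-2-carbaldehyde F5, MeMgBr gives the 1-[(2S,3R)-oxiranyl]ethan-1-ol F6, a second Dess–Martin oxidation gives the (2R,3R)-epoxy methyl ketone F7, and LiHMDS/Et3SiCl gives the (2R,3R)-epoxy enol silane F8. With Et3SiOTf this substrate can bond C1–C5 and C7–C8 from a single compact arrangement, in which the C1 methyl takes the face of H5, and H5 is now on the face of O4. This should give the cis-fused (3R,3aS,6R,8aR)-6,8a-dimethyl-3-(propan-2-yl)-3-[(triethylsilyl)oxy]-2,3,3a,5,6,8a-hexahydroazulen-4(1H)-one F9 (C1, C4 and C8 as in 21, C5 epimeric). DBU in toluene should then epimerise C5 next to the ketone, moving C6 from the side of the isopropyl group to the side of the silyloxy group, and give 21, where the route is rejoined.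

Step 14. What may go wrong: hydride delivery from the hindered tertiary alkoxyborohydride may be slow, so that intermolecular reduction from the other face, or dehydration and retro-aldol cleavage of the β-hydroxy ketone in acetic acid, competes. Fallback: set out from silyl ether 21 and use steric control followed by invertive esterification. NaBH4 in MeOH should attack the C6 carbonyl from the face opposite the C4 silyloxy group and the C1 methyl and give (3R,3aS,4R,6R,8aR)-6,8a-dimethyl-3-(propan-2-yl)-3-[(triethylsilyl)oxy]-1,2,3,3a,4,5,6,8a-octahydroazulen-4-ol F10. Mitsunobu esterification with 4-methoxybenzoic acid (PPh3, DIAD, toluene) installs the anisoate with inversion and gives (3R,3aS,4S,6R,8aR)-6,8a-dimethyl-3-(propan-2-yl)-3-[(triethylsilyl)oxy]-1,2,3,3a,4,5,6,8a-octahydroazulen-4-yl 4-methoxybenzoate F11. HF·pyridine removes the silyl group and returns the route to 25.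

Step 16. What may go wrong: poor facial selectivity, because the C8 methyl and the C6 ester lie on the face that must be attacked, so the peracid may add syn to the C1 methyl. Fallback: set out from 25 and reverse the facial sense by a halohydrin sequence. NBS in aqueous DME should form the bromonium ion on the face the peracid prefers, and water opens it anti at C9 to give (3R,3aS,4S,6R,7R,8R,8aS)-8-bromo-3,7-dihydroxy-6,8a-dimethyl-3-(propan-2-yl)decahydroazulen-4-yl 4-methoxybenzoate F12. NaH in THF closes the epoxide by displacing bromide from the opposite face and returns the route to 26.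

Further compounds
F1 | step 12 | ethyl (2Z,6E,8E)-3-iodo-6-methyldeca-2,6,8-trienoate | CCOC(=O)/C=C(\I)CC/C(C)=C/C=C/C
F2 | step 12 | ethyl (2Z,6E,8E)-6-methyl-3-(propan-2-yl)deca-2,6,8-trienoate | CCOC(=O)/C=C(\C(C)C)CC/C(C)=C/C=C/C
F3 | step 12 | (2Z,6E,8E)-6-methyl-3-(propan-2-yl)deca-2,6,8-trien-1-ol | OC/C=C(\C(C)C)CC/C(C)=C/C=C/C
F4 | step 12 | [(2S,3R)-3-[(3E,5E)-3-methylhepta-3,5-dien-1-yl]-3-(propan-2-yl)oxiran-2-yl]methanol | OC[C@@H]1O[C@@]1(C(C)C)CC/C(C)=C/C=C/C
F5 | step 12 | (2R,3R)-3-[(3E,5E)-3-methylhepta-3,5-dien-1-yl]-3-(propan-2-yl)oxirane-2-carbaldehyde | O=C[C@@H]1O[C@@]1(C(C)C)CC/C(C)=C/C=C/C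
F6 | step 12 | 1-[(2S,3R)-3-[(3E,5E)-3-methylhepta-3,5-dien-1-yl]-3-(propan-2-yl)oxiran-2-yl]ethan-1-ol (both carbinol epimers) | CC(O)[C@@H]1O[C@@]1(C(C)C)CC/C(C)=C/C=C/C
F7 | step 12 | 1-[(2R,3R)-3-[(3E,5E)-3-methylhepta-3,5-dien-1-yl]-3-(propan-2-yl)oxiran-2-yl]ethan-1-one | CC(=O)[C@@H]1O[C@@]1(C(C)C)CC/C(C)=C/C=C/C
F8 | step 12 | triethyl({1-[(2R,3R)-3-[(3E,5E)-3-methylhepta-3,5-dien-1-yl]-3-(propan-2-yl)oxiran-2-yl]ethenyl}oxy)silane | C=C(O[Si](CC)(CC)CC)[C@@H]1O[C@@]1(C(C)C)CC/C(C)=C/C=C/C
F9 | step 12 | (3R,3aS,6R,8aR)-6,8a-dimethyl-3-(propan-2-yl)-3-[(triethylsilyl)oxy]-2,3,3a,5,6,8a-hexahydroazulen-4(1H)-one | C[C@H]1C=C[C@@]2(C)CC[C@@](O[Si](CC)(CC)CC)(C(C)C)[C@H]2C(=O)C1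
F10 | step 14 | (3R,3aS,4R,6R,8aR)-6,8a-dimethyl-3-(propan-2-yl)-3-[(triethylsilyl)oxy]-1,2,3,3a,4,5,6,8a-octahydroazulen-4-ol | C[C@H]1C=C[C@@]2(C)CC[C@@](O[Si](CC)(CC)CC)(C(C)C)[C@@H]2[C@H](O)C1
F11 | step 14 | (3R,3aS,4S,6R,8aR)-6,8a-dimethyl-3-(propan-2-yl)-3-[(triethylsilyl)oxy]-1,2,3,3a,4,5,6,8a-octahydroazulen-4-yl 4-methoxybenzoate | COc1ccc(C(=O)O[C@H]2C[C@@H](C)C=C[C@@]3(C)CC[C@@](O[Si](CC)(CC)CC)(C(C)C)[C@H]23)cc1
F12 | step 16 | (3R,3aS,4S,6R,7R,8R,8aS)-8-bromo-3,7-dihydroxy-6,8a-dimethyl-3-(propan-2-yl)decahydroazulen-4-yl 4-methoxybenzoate | COc1ccc(C(=O)O[C@H]2C[C@@H](C)[C@@H](O)[C@H](Br)[C@@]3(C)CC[C@@](O)(C(C)C)[C@H]23)cc1
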